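## Retrosynthetic overview

1. The side chain is finished last: cross-metathesis of a terminal allyl carbinol with 2-methylbut-3-en-2-ol, after acetylation of the ring alcohol. The cycloheptane is closed just before that, at C5–C6 (azulene numbering), by an intramolecular Nozaki–Hiyama–Kishi reaction of an enol triflate with an aldehyde, which gives the allylic alcohol and the exocyclic methylene together.
2. The side-chain carbinol C2′ comes from Felkin–Anh allylation of an acetylcyclopentane; a nitrile is the latent methyl ketone/enol triflate and a dimethyl acetal the latent aldehyde.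
3. The acetylcyclopentane comes from a 1-acetylcyclopentene, made by ring contraction of a 1-methylcyclohexene. The enabling feature: ring carbon C1 of the cyclopentane (C1, C2, C3, C3a, C8a) carries the exocyclic carbinol carbon C2′ with its methyl. C2′ can therefore be placed back in a six-membered ring C2′–C1–C8a–C3a–C3–C2 as the methyl-bearing sp2 carbon of a cyclohexene; C1, C2′(CH3), C2 and C3 are then one isoprene unit.
4. The cyclohexene comes from isoprene and an (E)-2-methyl-2-enal by catalytic enantioselective Diels–Alder reaction. The E geometry makes C3a (quaternary, methyl) and C8a (H) trans; the catalyst sets their absolute configuration. The enal comes from a Wittig reaction.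
5. Order of ring formation: cyclohexene (step 2), cyclopentene by contraction (step 5), cycloheptane (step 11).

Key step: step 5

Assumption: the (R)-configured oxazaborolidinium catalyst is taken to deliver isoprene to the Si face of the α-carbon of the enal; should the sense prove opposite, the mirror-image catalyst is used and nothing else changes.

## Route

Step 1
Reactants: 1 4-oxobutanenitrile; 2 2-(triphenylphosphoranylidene)propanal
Product: 3 (4E)-5-methyl-6-oxohex-4-enenitrile
Conditions: toluene, 80 °C
Reagents that add atoms: 2-(triphenylphosphoranylidene)propanal, CC(C=O)=P(c1ccccc1)(c1ccccc1)c1ccccc1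
Why: Wittig olefination with a formyl-stabilised ylide should react only at the unhindered aliphatic aldehyde and give the (E)-trisubstituted enal, as is usual for stabilised ylides.

Step 2
Reactants: 3 (4E)-5-methyl-6-oxohex-4-enenitrile; 4 isoprene
Product: 5 3-[(1S,6S)-6-formyl-3,6-dimethylcyclohex-3-en-1-yl]propanenitrile
Conditions: isoprene (5 equiv), (R)-3,3-diphenyl-1-(o-tolyl)tetrahydropyrrolo[1,2-c][1,3,2]oxazaborole·HN(SO2CF3)2 (20 mol %), CH2Cl2, −78 to −20 °C
Reagents that add atoms: isoprene, C=CC(C)=C
Why: Lewis-acid-catalysed Diels–Alder reaction of a 2-methyl-2-alkenal: suprafacial addition to the (E)-enal fixes the formyl group on the quaternary carbon and the cyanoethyl chain on the neighbouring CH as trans, isoprene adds with "para" orientation, and the chiral oxazaborolidinium sets both new stereocentres by shielding one enal face.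

Step 3
Reactants: 5 3-[(1S,6S)-6-formyl-3,6-dimethylcyclohex-3-en-1-yl]propanenitrile; 6 (methoxymethyl)triphenylphosphonium chloride
Product: 7 3-[(1S,6S)-6-(2-methoxyethenyl)-3,6-dimethylcyclohex-3-en-1-yl]propanenitrile (E/Z mixture at the enol ether)
Conditions: MeOCH2PPh3Cl, KN(SiMe3)2, THF, 0 °C to rt
Reagents that add atoms: (methoxymethyl)triphenylphosphonium chloride, COC[P+](c1ccccc1)(c1ccccc1)c1ccccc1.[Cl-]
Why: Wittig methoxymethylenation of the non-enolisable aldehyde homologates it by one carbon; the enol ether geometry is of no consequence.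

Step 4
Reactants: 7 3-[(1S,6S)-6-(2-methoxyethenyl)-3,6-dimethylcyclohex-3-en-1-yl]propanenitrile; 8 methanol
Product: 9 3-[(1S,6R)-6-(2,2-dimethoxyethyl)-3,6-dimethylcyclohex-3-en-1-yl]propanenitrile
Conditions: MeOH, PPTS (cat.), rt
Reagents that add atoms: methanol, CO
Why: acid-catalysed Markovnikov addition of methanol to the enol ether (acetalisation) masks the homologated aldehyde in a form stable to ozone, base, hydrogenation and organometallics; the ring alkene and the nitrile should be inert to the weak acid.

Step 5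
Reactants: 9 3-[(1S,6R)-6-(2,2-dimethoxyethyl)-3,6-dimethylcyclohex-3-en-1-yl]propanenitrile
Product: 12 3-[(1R,5R)-2-acetyl-5-(2,2-dimethoxyethyl)-5-methylcyclopent-2-en-1-yl]propanenitrile, via keto-aldehyde 10 (not isolated), via aldol adduct 11 (not isolated)
Conditions: O3, CH2Cl2/MeOH, −78 °C; Me2S, −78 °C to rt; then KOH (0.2 equiv), MeOH, 0 °C to rt, one flask
Reagents that add atoms: ozone, [O-][O+]=O
Why: Ozone cleaves the only C=C bond, the trisubstituted alkene of the 1-methylcyclohexene, and reductive work-up gives keto-aldehyde 10, in which the methyl-bearing ring carbon has become a methyl ketone. Hydroxide then forms the internal enolate of that ketone, which adds to the aldehyde in a 5-(enolexo)-exo-trig aldol closure; adduct 11 loses water (E1cB) to the conjugated 1-acetylcyclopentene 12, so the six-membered ring is closed again one atom smaller with the excised carbon now exocyclic as the acetyl carbonyl. The closest known reaction type is the ozonolysis–intramolecular aldol ring contraction of 1-methylcyclohexenes (6-oxoheptanals) to 1-acetylcyclopentenes. No stereocentre formed here survives (both aldol centres are erased on dehydration), and the quaternary carbon and its tertiary neighbour are not enolisable, so their trans relationship from step 2 is kept. The selectivity needed is regiochemical (ketone CH2 enolate onto the aldehyde, not aldehyde enolate onto the ketone and not the methyl enolate onto the aldehyde); it is secured by ring size (five against seven), by the hindered position of the aldehyde α-CH2 next to the quaternary carbon, by hydroxide instead of amine catalysis, and by the Thorpe–Ingold effect of that quaternary carbon.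

Step 6
Reactants: 12 3-[(1R,5R)-2-acetyl-5-(2,2-dimethoxyethyl)-5-methylcyclopent-2-en-1-yl]propanenitrile
Product: 13 3-[(1S,2S,5R)-2-acetyl-5-(2,2-dimethoxyethyl)-5-methylcyclopentyl]propanenitrile
Conditions: H2 (1 atm), Pd/C, EtOAc, rt
Reagents that add atoms: none
Why: heterogeneous catalytic hydrogenation (syn addition) of the conjugated alkene should occur on the face opposite the allylic cyanoethyl chain and the angular methyl, giving the acetyl group cis to the chain, the kinetically formed (2S) centre; nitrile and acetal are untouched.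

Step 7
Reactants: 13 3-[(1S,2S,5R)-2-acetyl-5-(2,2-dimethoxyethyl)-5-methylcyclopentyl]propanenitrile; 14 allylmagnesium bromide
Product: 15 3-[(1S,2S,5R)-5-(2,2-dimethoxyethyl)-2-[(2S)-2-hydroxypent-4-en-2-yl]-5-methylcyclopentyl]propanenitrile
Conditions: CH2=CHCH2MgBr, THF, −78 °C; aq. NH4Cl
Reagents that add atoms: allylmagnesium bromide, C=CC[Mg]Br
Why: Grignard 1,2-addition under Felkin–Anh control: attack anti to the ring carbon that carries the cis chain (large group), with the ring CH2 as medium group, should give the (2S) tertiary carbinol; at −78 °C the ketone reacts far faster than the nitrile and faster than enolisation of the epimerisable α-centre.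

Step 8
Reactants: 15 3-[(1S,2S,5R)-5-(2,2-dimethoxyethyl)-2-[(2S)-2-hydroxypent-4-en-2-yl]-5-methylcyclopentyl]propanenitrile; 16 methyllithium
Product: 18 4-[(1S,2S,5R)-5-(2,2-dimethoxyethyl)-2-[(2S)-2-hydroxypent-4-en-2-yl]-5-methylcyclopentyl]butan-2-one, via ketimine 17 (not isolated)
Conditions: CH3Li (3.5 equiv), Et2O, −78 to 0 °C; aq. NH4Cl, rt
Reagents that add atoms: methyllithium, [Li]C; water, O
Why: addition of an organolithium to the nitrile stops at the N-lithio ketimine (the alkoxide formed first is inert), and ketimine 17 is hydrolysed on buffered aqueous work-up to the methyl ketone (ketone synthesis from nitriles); the dimethyl acetal should survive.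

Step 9
Reactants: 18 4-[(1S,2S,5R)-5-(2,2-dimethoxyethyl)-2-[(2S)-2-hydroxypent-4-en-2-yl]-5-methylcyclopentyl]butan-2-one; 19 N-phenylbis(trifluoromethanesulfonimide)
Product: 21 4-[(1S,2S,5R)-5-(2,2-dimethoxyethyl)-2-[(2S)-2-hydroxypent-4-en-2-yl]-5-methylcyclopentyl]but-1-en-2-yl trifluoromethanesulfonate, via dipotassium enolate 20 (not isolated)
Conditions: KN(SiMe3)2 (2.2 equiv), THF, −78 °C; PhNTf2, −78 to −20 °C
Reagents that add atoms: N-phenylbis(trifluoromethanesulfonimide), O=S(=O)(N(c1ccccc1)S(=O)(=O)C(F)(F)F)C(F)(F)F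
Why: kinetic deprotonation of the methyl ketone at the methyl group by the hindered amide base, then O-sulfonylation of the enolate, should give the terminal enol triflate; the hindered tertiary potassium alkoxide is not expected to be triflated at low temperature.

Step 10
Reactants: 21 4-[(1S,2S,5R)-5-(2,2-dimethoxyethyl)-2-[(2S)-2-hydroxypent-4-en-2-yl]-5-methylcyclopentyl]but-1-en-2-yl trifluoromethanesulfonate
Product: 22 4-[(1S,2S,5R)-2-[(2S)-2-hydroxypent-4-en-2-yl]-5-methyl-5-(2-oxoethyl)cyclopentyl]but-1-en-2-yl trifluoromethanesulfonate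
Conditions: PPTS (cat.), acetone/H2O, 40 °C
Reagents that add atoms: water, O
Why: mild acid-catalysed acetal hydrolysis liberates the aldehyde; the enol triflate and the tertiary homoallylic alcohol should tolerate pyridinium tosylate.

Step 11
Reactants: 22 4-[(1S,2S,5R)-2-[(2S)-2-hydroxypent-4-en-2-yl]-5-methyl-5-(2-oxoethyl)cyclopentyl]but-1-en-2-yl trifluoromethanesulfonate
Product: 23 (1S,3aR,5S,8aS)-1-[(2S)-2-hydroxypent-4-en-2-yl]-3a-methyl-6-methylidenedecahydroazulen-5-ol
Conditions: CrCl2 (8 equiv), NiCl2 (2 mol %), DMF, rt, high dilution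
Reagents that add atoms: none
Why: intramolecular Nozaki–Hiyama–Kishi reaction: zerovalent nickel inserts into the alkenyl triflate, transmetalation gives an alkenyl species of trivalent chromium that adds to the aldehyde and closes the seven-membered ring as the 2-methylidenecycloheptanol; the carbinol is expected to form with the hydroxyl anti to the angular methyl on the neighbouring quaternary carbon (the syn arrangement suffers a 1,3-interaction across the ring), i.e. (5S).

Step 12
Reactants: 23 (1S,3aR,5S,8aS)-1-[(2S)-2-hydroxypent-4-en-2-yl]-3a-methyl-6-methylidenedecahydroazulen-5-ol; 24 acetic anhydride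
Product: 25 (1S,3aR,5S,8aS)-1-[(2S)-2-hydroxypent-4-en-2-yl]-3a-methyl-6-methylidenedecahydroazulen-5-yl acetate
Conditions: Ac2O, pyridine, DMAP (cat.), CH2Cl2, 0 °C
Reagents that add atoms: acetic anhydride, CC(=O)OC(C)=O
Why: nucleophile-catalysed acylation should acetylate the secondary allylic alcohol selectively; the hindered tertiary alcohol does not react under these conditions.

Step 13
Reactants: 25 (1S,3aR,5S,8aS)-1-[(2S)-2-hydroxypent-4-en-2-yl]-3a-methyl-6-methylidenedecahydroazulen-5-yl acetate; 26 2-methylbut-3-en-2-ol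
Product: 27 (1S,3aR,5S,8aS)-1-[(2S,4E)-2,6-dihydroxy-6-methylhept-4-en-2-yl]-3a-methyl-6-methylidenedecahydroazulen-5-yl acetate (CNP0290154.1)
Conditions: 2-methylbut-3-en-2-ol (10 equiv), Hoveyda–Grubbs second-generation catalyst C31H38Cl2N2ORu (5 mol %), CH2Cl2, 40 °C
Reagents that add atoms: 2-methylbut-3-en-2-ol, C=CC(C)(C)O
Why: olefin cross-metathesis of the terminal alkene with excess tertiary allylic alcohol should give the (E)-disubstituted alkene; the 1,1-disubstituted exocyclic methylene next to the acetate is too hindered to take part.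

## Compound list

1 | 4-oxobutanenitrile | N#CCCC=O | starting material
2 | 2-(triphenylphosphoranylidene)propanal | CC(C=O)=P(c1ccccc1)(c1ccccc1)c1ccccc1 | starting material
3 | (4E)-5-methyl-6-oxohex-4-enenitrile | N#CCC/C=C(\C)C=O | intermediate
4 | isoprene (2-methylbuta-1,3-diene) | C=CC(C)=C | starting material
5 | 3-[(1S,6S)-6-formyl-3,6-dimethylcyclohex-3-en-1-yl]propanenitrile | N#CCC[C@H]1CC(C)=CC[C@]1(C)C=O | intermediate
6 | (methoxymethyl)triphenylphosphonium chloride | COC[P+](c1ccccc1)(c1ccccc1)c1ccccc1.[Cl-] | starting material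
7 | 3-[(1S,6S)-6-(2-methoxyethenyl)-3,6-dimethylcyclohex-3-en-1-yl]propanenitrile (E/Z mixture) | N#CCC[C@H]1CC(C)=CC[C@]1(C)C=COC | intermediate
8 | methanol | CO | starting material
9 | 3-[(1S,6R)-6-(2,2-dimethoxyethyl)-3,6-dimethylcyclohex-3-en-1-yl]propanenitrile | N#CCC[C@H]1CC(C)=CC[C@]1(C)CC(OC)OC | intermediate
10 | (4S,5R)-5-(2,2-dimethoxyethyl)-5-methyl-7-oxo-4-(2-oxopropyl)heptanenitrile (keto-aldehyde) | N#CCC[C@@H](CC(C)=O)[C@](C)(CC=O)CC(OC)OC | intermediate
11 | 3-[(1S,5R)-2-acetyl-5-(2,2-dimethoxyethyl)-3-hydroxy-5-methylcyclopentyl]propanenitrile (aldol adduct, mixture at C2 and C3) | N#CCC[C@H]1C(C(C)=O)C(O)C[C@]1(C)CC(OC)OC | intermediate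
12 | 3-[(1R,5R)-2-acetyl-5-(2,2-dimethoxyethyl)-5-methylcyclopent-2-en-1-yl]propanenitrile | N#CCC[C@H]1C(C(C)=O)=CC[C@]1(C)CC(OC)OC | intermediate
13 | 3-[(1S,2S,5R)-2-acetyl-5-(2,2-dimethoxyethyl)-5-methylcyclopentyl]propanenitrile | N#CCC[C@H]1[C@@H](C(C)=O)CC[C@]1(C)CC(OC)OC | intermediate
14 | allylmagnesium bromide | C=CC[Mg]Br | starting material
15 | 3-[(1S,2S,5R)-5-(2,2-dimethoxyethyl)-2-[(2S)-2-hydroxypent-4-en-2-yl]-5-methylcyclopentyl]propanenitrile | N#CCC[C@H]1[C@@H]([C@@](C)(O)CC=C)CC[C@]1(C)CC(OC)OC | intermediate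
16 | methyllithium | [Li]C | starting material
17 | 4-[(1S,2S,5R)-5-(2,2-dimethoxyethyl)-2-[(2S)-2-hydroxypent-4-en-2-yl]-5-methylcyclopentyl]butan-2-imine (ketimine) | CC(=N)CC[C@H]1[C@@H]([C@@](C)(O)CC=C)CC[C@]1(C)CC(OC)OC | intermediate
18 | 4-[(1S,2S,5R)-5-(2,2-dimethoxyethyl)-2-[(2S)-2-hydroxypent-4-en-2-yl]-5-methylcyclopentyl]butan-2-one | CC(=O)CC[C@H]1[C@@H]([C@@](C)(O)CC=C)CC[C@]1(C)CC(OC)OC | intermediate
19 | N-phenylbis(trifluoromethanesulfonimide) | O=S(=O)(N(c1ccccc1)S(=O)(=O)C(F)(F)F)C(F)(F)F | starting material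
20 | dipotassium salt of 18 (terminal enolate and tertiary alkoxide) | [K+].[K+].C=C([O-])CC[C@H]1[C@@H]([C@@](C)([O-])CC=C)CC[C@]1(C)CC(OC)OC | intermediate
21 | 4-[(1S,2S,5R)-5-(2,2-dimethoxyethyl)-2-[(2S)-2-hydroxypent-4-en-2-yl]-5-methylcyclopentyl]but-1-en-2-yl trifluoromethanesulfonate | C=C(OS(=O)(=O)C(F)(F)F)CC[C@H]1[C@@H]([C@@](C)(O)CC=C)CC[C@]1(C)CC(OC)OC | intermediate
22 | 4-[(1S,2S,5R)-2-[(2S)-2-hydroxypent-4-en-2-yl]-5-methyl-5-(2-oxoethyl)cyclopentyl]but-1-en-2-yl trifluoromethanesulfonate | C=C(OS(=O)(=O)C(F)(F)F)CC[C@H]1[C@@H]([C@@](C)(O)CC=C)CC[C@]1(C)CC=O | intermediate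
23 | (1S,3aR,5S,8aS)-1-[(2S)-2-hydroxypent-4-en-2-yl]-3a-methyl-6-methylidenedecahydroazulen-5-ol | C=C1CC[C@H]2[C@@H]([C@@](C)(O)CC=C)CC[C@]2(C)C[C@@H]1O | intermediate
24 | acetic anhydride | CC(=O)OC(C)=O | starting material
25 | (1S,3aR,5S,8aS)-1-[(2S)-2-hydroxypent-4-en-2-yl]-3a-methyl-6-methylidenedecahydroazulen-5-yl acetate | C=C1CC[C@H]2[C@@H]([C@@](C)(O)CC=C)CC[C@]2(C)C[C@@H]1OC(C)=O | intermediate
26 | 2-methylbut-3-en-2-ol | C=CC(C)(C)O | starting material
27 | (1S,3aR,5S,8aS)-1-[(2S,4E)-2,6-dihydroxy-6-methylhept-4-en-2-yl]-3a-methyl-6-methylidenedecahydroazulen-5-yl acetate | C=C1CC[C@H]2[C@@H]([C@@](C)(O)C/C=C/C(C)(C)O)CC[C@]2(C)C[C@@H]1OC(C)=O | target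

## Step count and risks

Total step count: 13. Longest linear sequence: 13 steps (from 4-oxobutanenitrile).

Steps most likely to fail:

Step 2. The catalysed cycloaddition of a trisubstituted enal with isoprene may turn over slowly and lose enantioselectivity, and the nitrile may compete for the boron centre. The fallback sets out from 3 (with 4) and comes back at 5. The cycloaddition is run with (CH3)2AlCl in CH2Cl2 without chiral control, which should give 5 together with its enantiomer 3-[(1R,6R)-6-formyl-3,6-dimethylcyclohex-3-en-1-yl]propanenitrile F1 as the racemate. Condensation of the racemate with (1S,2S)-N,N′-dimethyl-1,2-diphenylethane-1,2-diamine over molecular sieves should give two diastereomeric aminals, 3-[(1S,6S)-6-[(4S,5S)-1,3-dimethyl-4,5-diphenylimidazolidin-2-yl]-3,6-dimethylcyclohex-3-en-1-yl]propanenitrile F2 and 3-[(1R,6R)-6-[(4S,5S)-1,3-dimethyl-4,5-diphenylimidazolidin-2-yl]-3,6-dimethylcyclohex-3-en-1-yl]propanenitrile F3, which are separated by chromatography. Hydrolysis of F2 with dilute aqueous acid returns 5 and the diamine.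

Step 7. Facial discrimination in the addition to the methyl ketone may be insufficient, and the basic reagent may enolise and epimerise the α-centre. The fallback sets out from 13 and comes back at 15. Ketone 13 is treated with allylboronic acid pinacol ester in the presence of a chiral aminophenol-derived boron catalyst (catalyst-controlled allyl addition to ketones under neutral conditions), so that the configuration of the carbinol is fixed by the catalyst and not by the substrate, and no strong base is present.

Step 11. Ring closure to the seven-membered ring may be outrun by protodemetalation of the alkenyl–metal intermediate or by intermolecular coupling, and the new carbinol centre may form without useful selectivity. The fallback sets out from 18 and comes back at 23. Acetal hydrolysis of 18 (PPTS, aqueous acetone) should give the keto-aldehyde 4-[(1S,2S,5R)-2-[(2S)-2-hydroxypent-4-en-2-yl]-5-methyl-5-(2-oxoethyl)cyclopentyl]butan-2-one F4. Intramolecular reductive carbonyl coupling (McMurry reaction, TiCl3/Zn–Cu, DME, reflux, slow addition) should give the methylcycloheptene (2S)-2-[(1S,3aR,8aS)-3a,6-dimethyl-1,2,3,3a,4,7,8,8a-octahydroazulen-1-yl]pent-4-en-2-ol F5. Epoxidation with 3-chloroperbenzoic acid at the trisubstituted ring alkene, on the face opposite the angular methyl, should give (2S)-2-[(1S,3aR,5S,6R,8aS)-5,6-epoxy-3a,6-dimethyldecahydroazulen-1-yl]pent-4-en-2-ol F6. Isomerisation with diethylaluminium 2,2,6,6-tetramethylpiperidide, (C2H5)2AlNC9H18, which removes a proton from the methyl group, should give 23.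

## Further compounds

F1 | step 2 | 3-[(1R,6R)-6-formyl-3,6-dimethylcyclohex-3-en-1-yl]propanenitrile (enantiomer of 5, formed with 5 as the racemate) | N#CCC[C@@H]1CC(C)=CC[C@@]1(C)C=O
F2 | step 2 | 3-[(1S,6S)-6-[(4S,5S)-1,3-dimethyl-4,5-diphenylimidazolidin-2-yl]-3,6-dimethylcyclohex-3-en-1-yl]propanenitrile | CN1[C@@H](c2ccccc2)[C@@H](N(C)C1[C@@]3(C)CC=C(C)C[C@@H]3CCC#N)c2ccccc2
F3 | step 2 | 3-[(1R,6R)-6-[(4S,5S)-1,3-dimethyl-4,5-diphenylimidazolidin-2-yl]-3,6-dimethylcyclohex-3-en-1-yl]propanenitrile | CN1[C@@H](c2ccccc2)[C@@H](N(C)C1[C@]3(C)CC=C(C)C[C@H]3CCC#N)c2ccccc2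
F0 | step 7 | none | none
F4 | step 11 | 4-[(1S,2S,5R)-2-[(2S)-2-hydroxypent-4-en-2-yl]-5-methyl-5-(2-oxoethyl)cyclopentyl]butan-2-one | CC(=O)CC[C@H]1[C@@H]([C@@](C)(O)CC=C)CC[C@]1(C)CC=O
F5 | step 11 | (2S)-2-[(1S,3aR,8aS)-3a,6-dimethyl-1,2,3,3a,4,7,8,8a-octahydroazulen-1-yl]pent-4-en-2-ol | CC=1CC[C@H]2[C@@H]([C@@](C)(O)CC=C)CC[C@]2(C)CC=1
F6 | step 11 | (2S)-2-[(1S,3aR,5S,6R,8aS)-5,6-epoxy-3a,6-dimethyldecahydroazulen-1-yl]pent-4-en-2-ol | C[C@@]12CC[C@H]3[C@@H]([C@@](C)(O)CC=C)CC[C@]3(C)C[C@@H]1O2
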